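Everything rests on cutting the piperazine bond N4–C5, which runs across the 14-membered ansa ring formed by C2, its p-phenylene arm, the ether oxygen, the m-phenylene arm, C5, C6 and N1. The precursor is that macrocycle as a C5 ketone with nosyl on N1 and the C3 nitrogen masked as an azide, so that the amino ketone is only generated in the flask. Staudinger unmasking lets N4 condense across the ring and the imine is reduced at once: one operation forms N4–C5, closes the piperazine and sets C5 cis to C2 under control of the bridge. Guanine is annulated last onto an ortho-formylated phenol.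

Key step: step 10

Remark on the chemistry: the locants N1, C2, C3, N4, C5, C6 are those of the piperazine ring of the target (C2 carries the p-phenylene arm and comes from the amino acid, C5 carries the m-phenylene arm). Ns = 2-nitrophenylsulfonyl. The triaminopyrimidinone is assumed to be used as its commercial sulfate, and the target is written as the neutral free base.

Step 1
Reactants: 1 4-borono-L-phenylalanine
Product: 3 methyl (S)-3-(4-boronophenyl)-2-[(tert-butoxycarbonyl)amino]propanoate, via methyl ester hydrochloride 2 (not isolated)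
Conditions: SOCl2, MeOH, 0 °C to rt; evaporate; Boc2O, NaHCO3, THF/H2O, rt
Reagents that add atoms: methanol, CO; di-tert-butyl dicarbonate, CC(C)(C)OC(=O)OC(=O)OC(C)(C)C
Why: Fischer-type esterification with HCl generated in situ, then carbamate formation (Boc protection) on the liberated amine, are standard amino acid operations that touch neither the C2 stereocentre nor the boronic acid.

Step 2
Reactants: 3 methyl (S)-3-(4-boronophenyl)-2-[(tert-butoxycarbonyl)amino]propanoate
Product: 4 {4-[(2S)-2-[(tert-butoxycarbonyl)amino]-3-hydroxypropyl]phenyl}boronic acid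
Conditions: LiBH4, THF, 0 °C to rt; aq NH4Cl
Reagents that add atoms: none
Why: Borohydride reduction of the α-amino ester to the primary alcohol spares the carbamate, returns the boronic acid on aqueous work-up, and removes the only carbonyl that could have allowed epimerisation at C2.

Step 3
Reactants: 5 (3-hydroxy-4-methoxyphenyl)acetic acid
Product: 6 methyl (3-hydroxy-4-methoxyphenyl)acetate
Conditions: MeOH, cat. H2SO4, reflux
Reagents that add atoms: methanol, CO
Why: Acid-catalysed Fischer esterification masks the carboxylic acid so that only the phenol can bind copper in the coupling that follows.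

Step 4
Reactants: 4 {4-[(2S)-2-[(tert-butoxycarbonyl)amino]-3-hydroxypropyl]phenyl}boronic acid; 6 methyl (3-hydroxy-4-methoxyphenyl)acetate
Product: 7 methyl [3-(4-{(2S)-2-[(tert-butoxycarbonyl)amino]-3-hydroxypropyl}phenoxy)-4-methoxyphenyl]acetate
Conditions: 6 (2 equiv), Cu(OAc)2 (1 equiv), pyridine, 4 Å MS, CH2Cl2, air as terminal oxidant, rt
Reagents that add atoms: none
Why: Chan–Lam–Evans oxidative C–O coupling of an arylboronic acid with a phenol runs at room temperature, where the primary aliphatic alcohol and the carbamate N–H are poor partners, and no acidic sulfonamide N–H is yet present to compete for the arylcopper species.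

Step 5
Reactants: 7 methyl [3-(4-{(2S)-2-[(tert-butoxycarbonyl)amino]-3-hydroxypropyl}phenoxy)-4-methoxyphenyl]acetate
Product: 8 methyl [3-(4-{(2S)-3-azido-2-[(tert-butoxycarbonyl)amino]propyl}phenoxy)-4-methoxyphenyl]acetate
Conditions: PPh3, DIAD, (PhO)2P(O)N3, THF, 0 °C to rt
Reagents that add atoms: diphenylphosphoryl azide, [N-]=[N+]=NP(=O)(Oc1ccccc1)Oc1ccccc1
Why: Mitsunobu azidation displaces the activated primary alcohol by SN2 at a non-stereogenic carbon, so C2 is untouched, and the weakly acidic carbamate N–H does not cyclise onto the alkoxyphosphonium centre.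

Step 6
Reactants: 8 methyl [3-(4-{(2S)-3-azido-2-[(tert-butoxycarbonyl)amino]propyl}phenoxy)-4-methoxyphenyl]acetate
Product: 9 [3-(4-{(2S)-3-azido-2-[(tert-butoxycarbonyl)amino]propyl}phenoxy)-4-methoxyphenyl]acetic acid
Conditions: LiOH, THF/H2O, rt; then 1 M HCl to pH 3
Reagents that add atoms: lithium hydroxide, [Li+].[OH-]
Why: Saponification of the methyl arylacetate is orthogonal to the Boc and azide groups and cannot reach the remote stereocentre.

Step 7
Reactants: 9 [3-(4-{(2S)-3-azido-2-[(tert-butoxycarbonyl)amino]propyl}phenoxy)-4-methoxyphenyl]acetic acid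
Product: 11 tert-butyl N-[(2S)-1-azido-3-{4-[5-(3-diazo-2-oxopropyl)-2-methoxyphenoxy]phenyl}propan-2-yl]carbamate, via mixed carbonic anhydride 10 (not isolated)
Conditions: i-BuOCOCl, N-methylmorpholine, THF, −15 °C; then CH2N2, Et2O, 0 °C
Reagents that add atoms: diazomethane, C=[N+]=[N-]
Why: C-acylation of diazomethane by a mixed anhydride (the first stage of an Arndt–Eistert sequence) gives the diazoketone, and it is run while N1 is still a carbamate because an acidic nosylamide N–H would be methylated by diazomethane.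

Step 8
Reactants: 11 tert-butyl N-[(2S)-1-azido-3-{4-[5-(3-diazo-2-oxopropyl)-2-methoxyphenoxy]phenyl}propan-2-yl]carbamate
Product: 13 N-[(2S)-1-azido-3-{4-[5-(3-chloro-2-oxopropyl)-2-methoxyphenoxy]phenyl}propan-2-yl]-2-nitrobenzenesulfonamide, via amino chloroketone hydrochloride 12 (not isolated)
Conditions: HCl (4 M in dioxane), 0 °C to rt; evaporate; 2-NO2C6H4SO2Cl, NaHCO3, CH2Cl2/H2O, 0 °C
Reagents that add atoms: hydrogen chloride, Cl; 2-nitrobenzenesulfonyl chloride, O=S(=O)(Cl)c1ccccc1[N+](=O)[O-]
Why: Hydrogen chloride converts the diazoketone into the chloromethyl ketone (protonation, then chloride displacing N2) and cleaves the Boc group in the same flask, after which Schotten–Baumann sulfonylation of the ammonium salt is faster than alkylation of the amine by the chloroketone, as in the N-acylation of amino chloromethyl ketone salts.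

Step 9
Reactants: 13 N-[(2S)-1-azido-3-{4-[5-(3-chloro-2-oxopropyl)-2-methoxyphenoxy]phenyl}propan-2-yl]-2-nitrobenzenesulfonamide
Product: 14 (2S)-macrocyclic azido ketone [14-membered ring N1(Ns)–C2H(CH2N3)–CH2–(1,4-phenylene)–O–(4-methoxy-1,3-phenylene)–CH2–C5(=O)–C6H2–N1]
Conditions: Cs2CO3, cat. NaI, MeCN, 2 mM, slow addition, rt
Reagents that add atoms: none
Why: Fukuyama-type N-alkylation of the acidic nosylamide by the α-haloketone (activated in situ by Finkelstein exchange) is a fast SN2 reaction at a primary carbon that closes the still flexible 14-membered ring under high dilution with a base too weak to enolise the ketone appreciably.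

Step 10
Reactants: 14 (2S)-macrocyclic azido ketone
Product: 18 (2S,5S)-N1-nosyl O-methyl macrocyclic piperazine, via iminophosphorane 15 (not isolated), via amino ketone 16 (not isolated), via cyclic imine 17 (not isolated)
Conditions: PMe3, THF/H2O, rt; evaporate; NaBH(OAc)3, AcOH, ClCH2CH2Cl, 0 °C to rt
Reagents that add atoms: none
Why: Staudinger reduction of the azide in wet THF frees the amine N4 on C3, which adds to the C5 ketone across the ring and loses water to give cyclic imine 17, whose protonated form is reduced by triacetoxyborohydride; this is an intramolecular reductive amination of an amino ketone, run here transannularly. The piperazine ring (N4, C5, C6, N1, C2, C3) closes by 6-exo-trig attack of nitrogen on the carbonyl carbon. The new stereocentre C5 is set by the substrate: the N1 sulfonyl group (A1,3 strain) and the ansa chain hold the C2 arm axial, so the p-phenylene–O–m-phenylene bridge covers one face of the C=N bond, hydride enters from the open face and the C5 arylmethyl arm ends on the bridge side, cis to the C2 arm, which is (5S). The step needs facial selectivity at C5 and chemoselectivity for iminium over ketone; the bridge secures the first, since it cannot span a trans-2,5 arrangement, and the ring-enforced 1,6-relationship of amine and ketone together with the low reactivity of triacetoxyborohydride towards ketones secures the second. Because the amine is masked as an azide, the amino ketone never has to be stored, and any direct aza-Wittig closure of the iminophosphorane leads to the same imine.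

Step 11
Reactants: 18 (2S,5S)-N1-nosyl O-methyl macrocyclic piperazine
Product: 19 (2S,5S)-N1,N4-bis-nosyl O-methyl macrocyclic piperazine
Conditions: 2-NO2C6H4SO2Cl, Et3N, cat. DMAP, CH2Cl2, 0 °C to rt
Reagents that add atoms: 2-nitrobenzenesulfonyl chloride, O=S(=O)(Cl)c1ccccc1[N+](=O)[O-]
Why: Sulfonylation of the secondary amine N4 installs a second nosyl group that withstands the Lewis acid, formylation and oxidative steps ahead and can leave together with the N1 group in one final operation.

Step 12
Reactants: 19 (2S,5S)-N1,N4-bis-nosyl O-methyl macrocyclic piperazine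
Product: 20 (2S,5S)-N1,N4-bis-nosyl macrocyclic phenol
Conditions: BBr3, CH2Cl2, −78 to 0 °C; then H2O
Reagents that add atoms: none
Why: Lewis acid cleavage of the aryl methyl ether with boron tribromide frees the phenol while the diaryl ether, the sulfonamides and both stereocentres are inert.

Step 13
Reactants: 20 (2S,5S)-N1,N4-bis-nosyl macrocyclic phenol
Product: 21 (2S,5S)-N1,N4-bis-nosyl macrocyclic salicylaldehyde (CHO ortho to OH, meta to the C5 arm)
Conditions: MgCl2, Et3N, (CH2O)n, MeCN, reflux; then 1 M HCl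
Reagents that add atoms: formaldehyde (as paraformaldehyde), C=O
Why: Casnati–Skattebøl ortho-formylation delivers formaldehyde through the magnesium phenoxide to the only free position next to the hydroxyl, the other ortho position (aryloxy) and the para position (CH2) being substituted, and the fully substituted sulfonamide nitrogens cannot react with formaldehyde.

Step 14
Reactants: 21 (2S,5S)-N1,N4-bis-nosyl macrocyclic salicylaldehyde; 22 2,5,6-triaminopyrimidin-4(3H)-one sulfate
Product: 24 N1,N4-bis-nosyl guanipiperazine A, via Schiff base 23 (not isolated)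
Conditions: NaOAc, DMSO, 90 °C; then air (O2), 120 °C
Reagents that add atoms: none
Why: This is the oxidative cyclocondensation of an ortho-diamine with an aldehyde (aldehyde variant of the Traube purine synthesis), in which the most nucleophilic 5-amino group forms the Schiff base, the 6-amino group closes the imidazole ring and air in hot DMSO dehydrogenates it to the 8-arylguanine.

Step 15
Reactants: 24 N1,N4-bis-nosyl guanipiperazine A
Product: 25 guanipiperazine A
Conditions: PhSH, K2CO3, DMF, rt; reverse-phase purification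
Reagents that add atoms: none
Why: Fukuyama denosylation, in which thiolate adds to each 2-nitrophenylsulfonyl ring (SNAr through a Meisenheimer adduct) and releases the amine with loss of SO2, frees both piperazine nitrogens under conditions that leave the guanine, the phenol and the stereocentres alone.

Compound list
1 | 4-borono-L-phenylalanine, (S)-2-amino-3-(4-boronophenyl)propanoic acid | N[C@@H](Cc1ccc(cc1)B(O)O)C(=O)O | starting material
2 | methyl (S)-2-amino-3-(4-boronophenyl)propanoate hydrochloride (formed in situ) | N[C@@H](Cc1ccc(cc1)B(O)O)C(=O)OC.Cl | intermediate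
3 | methyl (S)-3-(4-boronophenyl)-2-[(tert-butoxycarbonyl)amino]propanoate | CC(C)(C)OC(=O)N[C@@H](Cc1ccc(cc1)B(O)O)C(=O)OC | intermediate
4 | {4-[(2S)-2-[(tert-butoxycarbonyl)amino]-3-hydroxypropyl]phenyl}boronic acid | CC(C)(C)OC(=O)N[C@@H](Cc1ccc(cc1)B(O)O)CO | intermediate
5 | (3-hydroxy-4-methoxyphenyl)acetic acid (homoisovanillic acid) | COc1ccc(CC(=O)O)cc1O | starting material
6 | methyl (3-hydroxy-4-methoxyphenyl)acetate | COC(=O)Cc1ccc(OC)c(O)c1 | intermediate
7 | methyl [3-(4-{(2S)-2-[(tert-butoxycarbonyl)amino]-3-hydroxypropyl}phenoxy)-4-methoxyphenyl]acetate | CC(C)(C)OC(=O)N[C@@H](Cc1ccc(cc1)Oc1cc(CC(=O)OC)ccc1OC)CO | intermediate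
8 | methyl [3-(4-{(2S)-3-azido-2-[(tert-butoxycarbonyl)amino]propyl}phenoxy)-4-methoxyphenyl]acetate | CC(C)(C)OC(=O)N[C@@H](Cc1ccc(cc1)Oc1cc(CC(=O)OC)ccc1OC)CN=[N+]=[N-] | intermediate
9 | [3-(4-{(2S)-3-azido-2-[(tert-butoxycarbonyl)amino]propyl}phenoxy)-4-methoxyphenyl]acetic acid | CC(C)(C)OC(=O)N[C@@H](Cc1ccc(cc1)Oc1cc(CC(=O)O)ccc1OC)CN=[N+]=[N-] | intermediate
10 | mixed anhydride of 9 with isobutyl hydrogen carbonate (formed in situ) | CC(C)(C)OC(=O)N[C@@H](Cc1ccc(cc1)Oc1cc(CC(=O)OC(=O)OCC(C)C)ccc1OC)CN=[N+]=[N-] | intermediate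
11 | tert-butyl N-[(2S)-1-azido-3-{4-[5-(3-diazo-2-oxopropyl)-2-methoxyphenoxy]phenyl}propan-2-yl]carbamate | CC(C)(C)OC(=O)N[C@@H](Cc1ccc(cc1)Oc1cc(CC(=O)C=[N+]=[N-])ccc1OC)CN=[N+]=[N-] | intermediate
12 | 1-(3-{4-[(2S)-2-amino-3-azidopropyl]phenoxy}-4-methoxyphenyl)-3-chloropropan-2-one hydrochloride (formed in situ) | N[C@@H](Cc1ccc(cc1)Oc1cc(CC(=O)CCl)ccc1OC)CN=[N+]=[N-].Cl | intermediate
13 | N-[(2S)-1-azido-3-{4-[5-(3-chloro-2-oxopropyl)-2-methoxyphenoxy]phenyl}propan-2-yl]-2-nitrobenzenesulfonamide | O=S(=O)(N[C@@H](Cc1ccc(cc1)Oc1cc(CC(=O)CCl)ccc1OC)CN=[N+]=[N-])c1ccccc1[N+](=O)[O-] | intermediate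
14 | (2S)-macrocyclic azido ketone: 14-membered ring N1(Ns)–C2H(CH2N3)–CH2–(1,4-phenylene)–O–(4-methoxy-1,3-phenylene; CH2 on C1, O on C3)–CH2–C5(=O)–C6H2–N1 | [N-]=[N+]=NC[C@@H]1Cc2ccc(cc2)Oc2cc(ccc2OC)CC(=O)CN1S(=O)(=O)c1ccccc1[N+](=O)[O-] | intermediate
15 | (2S)-macrocyclic ketone with CH2–N=PMe3 on C2 (iminophosphorane, formed in situ) | CP(C)(C)=NC[C@@H]1Cc2ccc(cc2)Oc2cc(ccc2OC)CC(=O)CN1S(=O)(=O)c1ccccc1[N+](=O)[O-] | intermediate
16 | (2S)-macrocyclic C5 ketone with N1-nosyl and free aminomethyl on C2 (formed in situ) | NC[C@@H]1Cc2ccc(cc2)Oc2cc(ccc2OC)CC(=O)CN1S(=O)(=O)c1ccccc1[N+](=O)[O-] | intermediate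
17 | (2S)-bicyclic imine: N1-nosyl 1,2,3,6-tetrahydropyrazine (N4=C5) bridged from C2 to C5 by the diaryl ether (formed in situ) | COc1ccc2cc1Oc1ccc(cc1)C[C@H]1CN=C(CN1S(=O)(=O)c1ccccc1[N+](=O)[O-])C2 | intermediate
18 | (2S,5S)-N1-nosyl O-methyl macrocyclic piperazine (cis-2,5; N4–H free) | COc1ccc2cc1Oc1ccc(cc1)C[C@H]1CN[C@H](CN1S(=O)(=O)c1ccccc1[N+](=O)[O-])C2 | intermediate
19 | (2S,5S)-N1,N4-bis-nosyl O-methyl macrocyclic piperazine | COc1ccc2cc1Oc1ccc(cc1)C[C@H]1CN([C@H](CN1S(=O)(=O)c1ccccc1[N+](=O)[O-])C2)S(=O)(=O)c1ccccc1[N+](=O)[O-] | intermediate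
20 | (2S,5S)-N1,N4-bis-nosyl macrocyclic phenol (OH ortho to the diaryl ether oxygen, para to the C5 arm) | Oc1ccc2cc1Oc1ccc(cc1)C[C@H]1CN([C@H](CN1S(=O)(=O)c1ccccc1[N+](=O)[O-])C2)S(=O)(=O)c1ccccc1[N+](=O)[O-] | intermediate
21 | (2S,5S)-N1,N4-bis-nosyl macrocyclic salicylaldehyde (CHO on the free carbon ortho to OH) | O=Cc1cc2cc(c1O)Oc1ccc(cc1)C[C@H]1CN([C@H](CN1S(=O)(=O)c1ccccc1[N+](=O)[O-])C2)S(=O)(=O)c1ccccc1[N+](=O)[O-] | intermediate
22 | 2,5,6-triaminopyrimidin-4(3H)-one sulfate | Nc1nc(N)c(N)c(=O)[nH]1.OS(=O)(=O)O | starting material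
23 | Schiff base of 21 with the 5-amino group of the triaminopyrimidinone (formed in situ) | Nc1nc(N)c(N=Cc2cc3cc(c2O)Oc2ccc(cc2)C[C@H]2CN([C@H](CN2S(=O)(=O)c2ccccc2[N+](=O)[O-])C3)S(=O)(=O)c2ccccc2[N+](=O)[O-])c(=O)[nH]1 | intermediate
24 | N1,N4-bis-nosyl guanipiperazine A (guanine C8 bonded to the former aldehyde carbon; 2S,5S) | Nc1nc2nc(-c3cc4cc(c3O)Oc3ccc(cc3)C[C@H]3CN([C@H](CN3S(=O)(=O)c3ccccc3[N+](=O)[O-])C4)S(=O)(=O)c3ccccc3[N+](=O)[O-])[nH]c2c(=O)[nH]1 | intermediate
25 | guanipiperazine A (2S,5S) | Nc1nc2nc(-c3cc4cc(c3O)Oc3ccc(cc3)C[C@H]3CN[C@H](CN3)C4)[nH]c2c(=O)[nH]1 | target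

Total step count: 15. Longest linear sequence: 14 steps (from 1 through steps 1, 2 and 4–15; step 3 prepares the second fragment).

Steps most likely to fail

Step 9. The ring closure may lose to intermolecular N-alkylation (oligomer formation), or the chloroketone may enolise on its benzylic side and decompose by a Favorskii-type path while the slow cyclisation is awaited. The fallback removes the enolisable electrophile. It sets out from 13, whose ketone is reduced with NaBH4 (MeOH, 0 °C) to the chlorohydrin F1 (both carbinol epimers, used together). Cs2CO3 in DMF at 60 °C under high dilution converts this into the terminal epoxide F2 (not isolated), which the sulfonamide anion opens at its CH2 terminus to give the macrocyclic β-hydroxy sulfonamide F3. Dess–Martin oxidation of F3 returns the route to 14.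

Step 10. Hydride delivery may show insufficient facial selectivity, or the α-sulfonamido imine may tautomerise and lose sulfinate before it is reduced. The fallback forms N4–C5 by substitution instead of reduction, so that C5 is set by inversion of a carbinol. It sets out from 14: NaBH4 reduction gives the C5 carbinols, from which the (5R)-epimer, azido alcohol F4, is separated (the other epimer is returned to 14 by Dess–Martin oxidation). Staudinger reduction (PMe3, THF/H2O) gives the amino alcohol F5, and NsCl/Et3N gives the bis-sulfonamide alcohol F6. A transannular Fukuyama–Mitsunobu cyclisation (PPh3, DIAD, THF) then closes the piperazine with inversion at C5 and rejoins the route at 19.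

Step 14. Dehydrogenation after ring closure may stay incomplete, the Schiff base may revert hydrolytically, or the electron-rich aminopyrimidine may be over-oxidised in hot DMSO. The fallback is the acylative Traube sequence, which needs no oxidant at the ring-forming stage. It sets out from 21: Pinnick oxidation (NaClO2, NaH2PO4, 2-methyl-2-butene, t-BuOH/H2O) gives the salicylic acid F7. Carbodiimide coupling (EDC·HCl, HOBt, DMF) with 22, freed from its sulfate with NaHCO3, acylates the 5-amino group to give the amide F8. Silylative cyclodehydration (hexamethyldisilazane, cat. (NH4)2SO4, reflux) closes the imidazole ring and returns the route to 24.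

Further compounds
F1 | step 9 | N-[(2S)-1-azido-3-{4-[5-(3-chloro-2-hydroxypropyl)-2-methoxyphenoxy]phenyl}propan-2-yl]-2-nitrobenzenesulfonamide (carbinol epimers) | O=S(=O)(N[C@@H](Cc1ccc(cc1)Oc1cc(CC(O)CCl)ccc1OC)CN=[N+]=[N-])c1ccccc1[N+](=O)[O-]
F2 | step 9 | N-[(2S)-1-azido-3-{4-[2-methoxy-5-(oxiran-2-ylmethyl)phenoxy]phenyl}propan-2-yl]-2-nitrobenzenesulfonamide (epoxide epimers, not isolated) | O=S(=O)(N[C@@H](Cc1ccc(cc1)Oc1cc(CC2CO2)ccc1OC)CN=[N+]=[N-])c1ccccc1[N+](=O)[O-]
F3 | step 9 | (2S)-macrocyclic azido alcohol, the C5 carbinol of 14 (C5 epimers) | [N-]=[N+]=NC[C@@H]1Cc2ccc(cc2)Oc2cc(ccc2OC)CC(O)CN1S(=O)(=O)c1ccccc1[N+](=O)[O-]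
F4 | step 10 | (2S,5R)-macrocyclic azido alcohol | [N-]=[N+]=NC[C@@H]1Cc2ccc(cc2)Oc2cc(ccc2OC)C[C@@H](O)CN1S(=O)(=O)c1ccccc1[N+](=O)[O-]
F5 | step 10 | (2S,5R)-macrocyclic amino alcohol (free aminomethyl on C2) | NC[C@@H]1Cc2ccc(cc2)Oc2cc(ccc2OC)C[C@@H](O)CN1S(=O)(=O)c1ccccc1[N+](=O)[O-]
F6 | step 10 | (2S,5R)-macrocyclic alcohol with N1-nosyl and nosylamidomethyl on C2 | O=[N+]([O-])c1ccccc1S(=O)(=O)NC[C@@H]1Cc2ccc(cc2)Oc2cc(ccc2OC)C[C@@H](O)CN1S(=O)(=O)c1ccccc1[N+](=O)[O-]
F7 | step 14 | (2S,5S)-N1,N4-bis-nosyl macrocyclic salicylic acid (CO2H in place of CHO of 21) | OC(=O)c1cc2cc(c1O)Oc1ccc(cc1)C[C@H]1CN([C@H](CN1S(=O)(=O)c1ccccc1[N+](=O)[O-])C2)S(=O)(=O)c1ccccc1[N+](=O)[O-]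
F8 | step 14 | N-(2,6-diamino-4-oxo-3,4-dihydropyrimidin-5-yl) amide of F7 | Nc1nc(N)c(NC(=O)c2cc3cc(c2O)Oc2ccc(cc2)C[C@H]2CN([C@H](CN2S(=O)(=O)c2ccccc2[N+](=O)[O-])C3)S(=O)(=O)c2ccccc2[N+](=O)[O-])c(=O)[nH]1
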